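The earlier runs and the new flask are simulated for an exercise; noise was put on by code.

Imd is the product I want, and the step Rea + Imd -> Imd2 + Bpr takes it away, while full conversion to Imd3 asks 3 Rea per Sbt.

| flask | Sbt | Rea | remark | time |
|---|---|---|---|---|
| zeta | 0.50 M | 2.1 M | run made earlier |  |
| gamma | 1 M | 1.5 M | run made earlier |  |
| flask | 0.50 M | 1.50 M |  | 5.0 d |

| run | time / d | Imd / % | Imd3 / % |
|---|---|---|---|
| zeta | 0.417 | 36.6 | 34.2 |
| zeta | 0.833 | 15.2 | 65.9 |
| zeta | 1.25 | 8.8 | 78.8 |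
| zeta | 1.67 | 5.4 | 88.8 |
| zeta | 2.00 | 1.9 | 91.0 |
| zeta | 2.50 | 1.2 | 94.0 |
| zeta | 3.00 | 0.7 | 97.4 |
| gamma | 0.625 | 53.4 | 12.6 |
| gamma | 1.25 | 50.4 | 14.0 |
| gamma | 1.67 | 48.3 | 15.9 |
| gamma | 2.50 | 47.4 | 16.9 |
| gamma | 3.00 | 47.7 | 18.7 |

(scatter of a reading: 1 percentage point)

- percent here means Sbt units held: one Ofp counts as two
- steps under discussion: Sbt + Rea -> Imd + Bpr; Rea + Imd -> Imd2 + Bpr; Rea + Imd2 -> Imd3 + Bpr; Sbt + Imd2 -> Ofp

- equivalents of Rea to Sbt, everything else as given, that leave most Imd at 5.0 d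
- the amount of Imd then, in percent of the Sbt charged
- the amount of Imd with the amounts as given

At the bench I would say that with Rea in excess, Imd falls pseudo-first-order, with half-life ln(2)/(k[Rea]). In the zeta run Imd drops from 15.2% at 0.833 d to 1.2% at 2.50 d. At the middle reading the balance gives [Rea] = 0.683 M, if I count whatever is neither Imd nor Imd3 as Imd2. So k, the rate constant of Imd per molar of Rea, reads 2.23 M⁻¹ d⁻¹. It is a rough reading, since 1.2% carries a scatter of 1 percentage point.

The border is the charge over the demand, [Rea]/(3[Sbt]): 1.40 in zeta but 1.00 in this flask. Here no fixed excess exists to put into the rule.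

So I solve both ends. Early, at the charged [Rea], the half-life is 0.207 d, short against 5.0 d, so I start the tail from 0.50 M at zero time. Late, setting Ofp aside, [Rea] equals 2[Imd] + [Imd2]. Zeta at 1.25 d suggests [Rea] = 3.41[Imd], so 1/[Imd] climbs steadily and I commit to 5.00%.

The forecast says 1.25 equiv, 54% and 9%, calling “the tail is second-order”, and its last figure stands above mine.

The flask gives 5.23% Imd, and its best is 55.4% at 1.05 equiv.

    Sbt + Rea → Imd + Bpr (k = 0.250 M⁻¹ h⁻¹)
    Rea + Imd → Imd2 + Bpr (k = 0.0890 M⁻¹ h⁻¹)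
    Rea + Imd2 → Imd3 + Bpr (k = 0.140 M⁻¹ h⁻¹)
    Sbt + Imd2 → Ofp (k = 0.0620 M⁻¹ h⁻¹)

At 5.0 d this flask still holds 7.44% of its Rea, [Rea] = 0.112 M, which with k makes the Imd half-life 2.78 d. A further flask, like this one but charged 0.60 M Rea, lies outside the half-life rule with k, for Rea is no excess there: at 5.0 d it keeps 0.119% of its Rea, [Rea] = 7.13 × 10⁻⁴ M, against [Imd] = 0.272 M.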